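**Retrosynthetic overview**

Feature: ring A (C10, C11, C12, C22, C21, C23; atoms numbered in target SMILES order) carries three contiguous methines C12, C22, C21 with C13/C16 trans and C16/C18 cis. This is the imprint of an E-enal adding across C11 and C21 of an (E,E)-diene C11=C10–C23=C21 once the ring alkene is parked at C10=C23; SiMe3 on C11 makes that alkene an allylsilane.
Late stage: ring D (spiro cyclopentanone C23/C24/C25/C27/C28) by allylsilane–aldehyde closure of C23–C28, which returns the alkene to C10=C11; before it ring B (lactone O15–C13), C19 (MeCeCl2) and ring C (cyclopentane, C16–C17 aldol).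
Ring A: iminium-catalysed Diels–Alder of silyl diene 23 with methyl (E)-4-oxobut-2-enoate 24 (bonds C11–C12 and C21–C22).
Diene 23: C10–C23 Suzuki coupling of (Z)-β-boryl vinylsilane 9 (C4 set by rhodium-catalysed conjugate addition) with (E)-vinyl iodide 22 (from but-3-yn-2-one and 1,3-dithiane).
Ring order: A, then C, then B, then D.

Key step: step 14

Remark: compounds 1, 2, 10, 15, 16 and 24 are taken as purchasable; the C16 carbinol from the aldol (step 16) is treated as provisional and is reset in steps 18 and 19, so any 16R epimer formed early would lactonise after step 17 and rejoin the route at 33.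

**Route**

Step 1
Reactants: 1 5,6-dihydro-2H-pyran-2-one; 2 isopropenylboronic acid pinacol ester
Product: 3 (S)-4-(prop-1-en-2-yl)oxan-2-one
Conditions: [Rh(cod)OH]2 (2.5 mol%), (S)-BINAP [(S)-2,2'-bis(diphenylphosphino)-1,1'-binaphthyl] (6 mol%), dioxane/H2O (10:1), 50 °C
Reagents that add atoms: none
Why: Rhodium-catalysed asymmetric 1,4-addition of an alkenylboron reagent to an unsaturated lactone (Hayashi–Miyaura reaction) sets C4; (S)-BINAP is expected to give the S lactone by the facial sense established for cyclic enones and lactones, and the cyclic acceptor excludes 1,6-addition.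

Step 2
Reactants: 3 (S)-4-(prop-1-en-2-yl)oxan-2-one
Product: 4 methyl (S)-5-hydroxy-3-(prop-1-en-2-yl)pentanoate
Conditions: MeOH, Et3N, rt; concentrated cold and used directly
Reagents that add atoms: methanol, CO
Why: Base-catalysed ring-opening transesterification in methanol as solvent should give the open hydroxy ester (used at once to avoid relactonisation) and leaves C4, which is β to the carbonyl, untouched.

Step 3
Reactants: 4 methyl (S)-5-hydroxy-3-(prop-1-en-2-yl)pentanoate
Product: 5 methyl (S)-5-oxo-3-(prop-1-en-2-yl)pentanoate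
Conditions: Dess–Martin periodinane, NaHCO3, CH2Cl2, 0 °C → rt
Reagents that add atoms: none
Why: Dess–Martin oxidation of the primary alcohol to the aldehyde is buffered and non-epimerising, and the stereocentre is β to both carbonyl groups.

Step 4
Reactants: 5 methyl (S)-5-oxo-3-(prop-1-en-2-yl)pentanoate
Product: 7 methyl (S)-3-(prop-1-en-2-yl)pent-4-ynoate, via alkenyl nonaflate 6 (not isolated)
Conditions: C4F9SO2F (1.2 equiv), phosphazene base P2-Et [EtN=P(NMe2)2–N=P(NMe2)3] (2.2 equiv), DMF, −20 °C → rt
Reagents that add atoms: none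
Why: One-pot conversion of an enolisable aldehyde into a terminal alkyne (O-sulfonylation of the enolate, then base-induced elimination of nonaflate) keeps both carbons as C10 and C11, and the base is too weak to remove the C4 proton.

Step 5
Reactants: 7 methyl (S)-3-(prop-1-en-2-yl)pent-4-ynoate
Product: 8 methyl (S)-3-(prop-1-en-2-yl)-5-(trimethylsilyl)pent-4-ynoate
Conditions: Me3SiOTf, Et3N, Zn(OTf)2 (10 mol%), CH2Cl2, rt
Reagents that add atoms: trimethylsilyl trifluoromethanesulfonate, C[Si](C)(C)OS(=O)(=O)C(F)(F)F
Why: Zinc-catalysed C-silylation of a terminal alkyne (zinc acetylide trapped by the silyl triflate) avoids strong base, so the ester and the skipped enyne should survive.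

Step 6
Reactants: 8 methyl (S)-3-(prop-1-en-2-yl)-5-(trimethylsilyl)pent-4-ynoate
Product: 9 methyl (3R,4Z)-3-(prop-1-en-2-yl)-4-(4,4,5,5-tetramethyl-1,3,2-dioxaborolan-2-yl)-5-(trimethylsilyl)pent-4-enoate
Conditions: B2pin2 (1.1 equiv), CuCl (5 mol%), NaOt-Bu (10 mol%), P(p-tol)3 (6 mol%), MeOH (2 equiv), THF, rt
Reagents that add atoms: bis(pinacolato)diboron, CC1(C)OB(OC1(C)C)B1OC(C)(C)C(C)(C)O1
Why: Copper-catalysed formal hydroboration of a silylalkyne (syn borylcupration with copper α to silicon, then protonation) should place boron on C10 and hydrogen on C11 cis to it, so silicon is cis to the C4 branch as the diene requires; the C4 descriptor changes to R only because boron alters the priorities.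

Step 7
Reactants: 10 but-3-yn-2-one
Product: 11 2-ethynyl-2-methyl-1,3-dioxolane
Conditions: Me3SiOCH2CH2OSiMe3, Me3SiOTf (cat.), CH2Cl2, −78 → −20 °C
Reagents that add atoms: 1,2-bis(trimethylsilyloxy)ethane, C[Si](C)(C)OCCO[Si](C)(C)C
Why: Low-temperature ketalisation with the bis-silyl ether of ethylene glycol masks the ynone carbonyl (the future C18) without conjugate addition to the alkyne.

Step 8
Reactants: 11 2-ethynyl-2-methyl-1,3-dioxolane
Product: 13 3-(2-methyl-1,3-dioxolan-2-yl)prop-2-yn-1-ol, via lithium acetylide 12 (not isolated)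
Conditions: n-BuLi, THF, −78 °C; then (CH2O)n, −78 °C → rt
Reagents that add atoms: formaldehyde (as paraformaldehyde), C=O
Why: Hydroxymethylation of a lithium acetylide adds C24 by a standard 1,2-addition to formaldehyde.

Step 9
Reactants: 13 3-(2-methyl-1,3-dioxolan-2-yl)prop-2-yn-1-ol
Product: 14 2-(3-bromoprop-1-yn-1-yl)-2-methyl-1,3-dioxolane
Conditions: CBr4, PPh3, 2,6-lutidine, CH2Cl2, 0 °C
Reagents that add atoms: tetrabromomethane, BrC(Br)(Br)Br
Why: The Appel reaction converts the propargylic alcohol into the bromide under near-neutral conditions that the ketal tolerates.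

Step 10
Reactants: 15 1,3-dithiane; 16 tert-butyl(2-iodoethoxy)dimethylsilane
Product: 18 tert-butyl[2-(1,3-dithian-2-yl)ethoxy]dimethylsilane, via 2-lithio-1,3-dithiane 17 (not isolated)
Conditions: n-BuLi, THF, −30 °C; then 16, −78 → 0 °C
Reagents that add atoms: none
Why: Corey–Seebach alkylation of lithiated dithiane with a primary iodide installs C27 and C28 on the masked C25 carbonyl.

Step 11
Reactants: 18 tert-butyl[2-(1,3-dithian-2-yl)ethoxy]dimethylsilane; 14 2-(3-bromoprop-1-yn-1-yl)-2-methyl-1,3-dioxolane
Product: 20 dithiane alkyne, via lithiated dithiane 19 (not isolated)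
Conditions: t-BuLi, THF/HMPA (10:1), −78 °C; then 14, −78 → −20 °C
Reagents that add atoms: none
Why: A second Corey–Seebach alkylation forms C24–C25 by SN2 at the propargylic bromide; SN2' attack is disfavoured because the alkyne terminus carries the quaternary ketal carbon.

Step 12
Reactants: 20 dithiane alkyne
Product: 22 (E)-vinyl iodide, via alkenylzirconocene 21 (not isolated)
Conditions: Cp2Zr(H)Cl (1.5 equiv), THF, rt; then I2, THF, 0 °C
Reagents that add atoms: iodine, II
Why: Syn hydrozirconation should put zirconium on C23, the alkyne carbon remote from the quaternary ketal carbon, and iodinolysis with retention then gives the iodide with H21 cis to iodine, so C18 is cis to C24.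

Step 13
Reactants: 9 (Z)-β-boryl vinylsilane; 22 (E)-vinyl iodide
Product: 23 silyl diene, methyl (3S,4E,5E)-5-({2-[2-(tert-butyldimethylsilyloxy)ethyl]-1,3-dithian-2-yl}methyl)-6-(2-methyl-1,3-dioxolan-2-yl)-3-(prop-1-en-2-yl)-4-[(trimethylsilyl)methylidene]hex-5-enoate
Conditions: Pd(PPh3)4 (10 mol%), TlOEt (1.8 equiv), THF/H2O (3:1), rt
Reagents that add atoms: none
Why: Suzuki–Miyaura coupling joins C10 and C23 with retention at both sp2 carbons, and TlOEt accelerates transmetalation of the hindered boronate at room temperature so the methyl ester is not hydrolysed.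

Step 14
Reactants: 23 silyl diene; 24 methyl (E)-4-oxobut-2-enoate
Product: 27 ring A allylsilane adduct, via dienophile iminium salt 25 (not isolated), via adduct iminium salt 26 (not isolated)
Conditions: (5R)-5-benzyl-2,2,3-trimethylimidazolidin-4-one·CF3CO2H (20 mol%), 24 (1.5 equiv), MeCN/H2O (95:5), −20 → 0 °C
Reagents that add atoms: none
Why: The amine salt condenses with the aldehyde of 24 to the E-configured iminium ion 25, which adds suprafacially across C11 and C21 of the s-cis diene 23 in a concerted but asynchronous [4+2] cycloaddition (C11–C12 bonding ahead of C21–C22), and hydrolysis of the adduct iminium 26 releases 27 and the amine. The closest known reaction types are imidazolidinone-catalysed Diels–Alder reactions of enals with acyclic dienes and cycloadditions of 1-silyl-1,3-dienes that give cyclic allylsilanes. Ring A is closed by intermolecular [4+2] annulation, both σ bonds forming on one face of each partner and the alkene emerging at C10=C23. C12 and C22 take their trans relationship from the E dienophile and their absolute sense (12R,22R) from the catalyst, whose 5R benzyl group covers one face of the iminium π system; C11 and C21 follow from the E,E diene (Si and C18 outward, hence cis) and from the iminium-endo transition state, which places C16 cis to both. The step needs C12-to-C11 regiochemistry, endo orientation of the iminium and one diene face: the silyl terminus C11 directs "meta" (β-silicon stabilisation of charge at C10) and the carbon-substituted, inductively deactivated terminus C21 directs "ortho", so both pair the iminium β-carbon C12 with C11, while secondary overlap of the iminium favours endo. The C4 centre is remote from the reacting termini and should be overridden by the catalyst, and the allylic ketal, silyl ether and vinylsilane are expected to tolerate the weakly acidic, low-water medium.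

Step 15
Reactants: 27 ring A allylsilane adduct
Product: 28 keto aldehyde
Conditions: pyridinium p-toluenesulfonate (0.3 equiv), acetone/H2O (10:1), 45 °C
Reagents that add atoms: water, O
Why: Mild acid-catalysed hydrolysis of the dioxolane (now an ordinary, non-allylic ketal) frees the C18 methyl ketone; the acid is too weak to protodesilylate the allylsilane or cleave the silyl ether.

Step 16
Reactants: 28 keto aldehyde
Product: 29 ring C ketol
Conditions: L-proline (30 mol%), DMSO, rt
Reagents that add atoms: none
Why: Proline-catalysed intramolecular aldol addition (enamine catalysis, methyl ketone donor onto an α-branched aldehyde acceptor, 5-enolexo) closes ring C at C16–C17 without dehydration; the cis C21/C22 branches give a cis ring fusion, and the C16 hydroxyl is expected on the convex face (16S) because the concave face is occupied by C12 and its ester.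

Step 17
Reactants: 29 ring C ketol
Product: 30 diol
Conditions: MeLi (3.5 equiv), CeCl3 (4 equiv, dried), THF, −78 °C
Reagents that add atoms: methyllithium, [Li]C
Why: Organocerium 1,2-addition to the C18 ketone is non-basic and faster than attack on the two esters, and the methyl group should arrive on the convex face of the cis-fused bicycle, anti to C23, giving 18S with C19 convex and O20 concave.

Step 18
Reactants: 30 diol
Product: 31 C16 ketone
Conditions: SO3·pyridine, DMSO, i-Pr2NEt, CH2Cl2, 0 °C
Reagents that add atoms: none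
Why: Parikh–Doering oxidation converts only the secondary C16 carbinol (the tertiary C18 alcohol, dithiane and allylsilane are inert) and erases the provisional C16 configuration.

Step 19
Reactants: 31 C16 ketone
Product: 33 ring B lactone, via 16R diol ester 32 (not isolated)
Conditions: NaBH4, MeOH/CH2Cl2 (1:1), −40 °C; then pyridinium p-toluenesulfonate (cat.), toluene, 50 °C
Reagents that add atoms: none
Why: Hydride reduction from the convex face (the concave face is blocked by ring A and the C13 ester) should give the 16R alcohol cis to C12 and to the C18 hydroxyl, which then closes the γ-lactone with the C13 ester by acid-catalysed transesterification.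

Step 20
Reactants: 33 ring B lactone
Product: 34 primary alcohol
Conditions: HF·pyridine, pyridine, THF, 0 °C → rt
Reagents that add atoms: none
Why: Buffered fluoride cleavage of the primary silyl ether frees O–C28 while the allylsilane, tertiary alcohol and lactone should be unaffected.

Step 21
Reactants: 34 primary alcohol
Product: 35 C28 aldehyde
Conditions: SO3·pyridine, DMSO, i-Pr2NEt, CH2Cl2, 0 °C
Reagents that add atoms: none
Why: Parikh–Doering oxidation gives the aldehyde under conditions that spare the dithiane and are too mild for β-elimination of sulfur.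

Step 22
Reactants: 35 C28 aldehyde
Product: 36 spiro alcohol dithiane
Conditions: BF3·OEt2 (2 equiv), CH2Cl2, −78 → −40 °C; aq. NaHCO3
Reagents that add atoms: none
Why: Intramolecular Hosomi–Sakurai reaction (SE2'): C23 attacks the BF3-activated aldehyde on the face anti to silicon, which is also the face opposite the pseudo-axial C18 branch on C21, closing ring D and moving the alkene to C10=C11 (C23 R); a synclinal transition state with the complexed oxygen over the alkene side and the aldehyde hydrogen toward C21 should give 28S.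

Step 23
Reactants: 36 spiro alcohol dithiane
Product: 37 CNP0255095.1 (target)
Conditions: MeI (excess), CaCO3, MeCN/H2O (9:1), 45 °C
Reagents that add atoms: water, O
Why: S-Methylation and hydrolysis of the dithiane under buffered, near-neutral conditions unmasks the C25 ketone without dehydrating the new β-hydroxy ketone or disturbing the alkenes, alcohols and lactone.

**Compound list**

1 | 5,6-dihydro-2H-pyran-2-one | O=C1C=CCCO1 | starting material
2 | isopropenylboronic acid pinacol ester | C=C(C)B1OC(C)(C)C(C)(C)O1 | starting material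
3 | (S)-4-(prop-1-en-2-yl)oxan-2-one | C=C(C)[C@H]1CCOC(=O)C1 | intermediate
4 | methyl (S)-5-hydroxy-3-(prop-1-en-2-yl)pentanoate | C=C(C)[C@H](CC(=O)OC)CCO | intermediate
5 | methyl (S)-5-oxo-3-(prop-1-en-2-yl)pentanoate | C=C(C)[C@H](CC(=O)OC)CC=O | intermediate
6 | methyl (3R)-5-(nonafluorobutylsulfonyloxy)-3-(prop-1-en-2-yl)pent-4-enoate, E/Z mixture (same spatial arrangement at C3 as 5) | C=C(C)[C@H](CC(=O)OC)C=COS(=O)(=O)C(F)(F)C(F)(F)C(F)(F)C(F)(F)F | intermediate (not isolated)
7 | methyl (S)-3-(prop-1-en-2-yl)pent-4-ynoate | C=C(C)[C@H](CC(=O)OC)C#C | intermediate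
8 | methyl (S)-3-(prop-1-en-2-yl)-5-(trimethylsilyl)pent-4-ynoate | C=C(C)[C@H](CC(=O)OC)C#C[Si](C)(C)C | intermediate
9 | methyl (3R,4Z)-3-(prop-1-en-2-yl)-4-(pinacolboryl)-5-(trimethylsilyl)pent-4-enoate | C=C(C)[C@H](CC(=O)OC)/C(B1OC(C)(C)C(C)(C)O1)=C\[Si](C)(C)C | intermediate
10 | but-3-yn-2-one | CC(=O)C#C | starting material
11 | 2-ethynyl-2-methyl-1,3-dioxolane | CC1(C#C)OCCO1 | intermediate
12 | lithium acetylide of 11 | CC1(C#C[Li])OCCO1 | intermediate (not isolated)
13 | 3-(2-methyl-1,3-dioxolan-2-yl)prop-2-yn-1-ol | CC1(C#CCO)OCCO1 | intermediate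
14 | 2-(3-bromoprop-1-yn-1-yl)-2-methyl-1,3-dioxolane | CC1(C#CCBr)OCCO1 | intermediate
15 | 1,3-dithiane | C1CSCSC1 | starting material
16 | tert-butyl(2-iodoethoxy)dimethylsilane | CC(C)(C)[Si](C)(C)OCCI | starting material
17 | 2-lithio-1,3-dithiane | [Li]C1SCCCS1 | intermediate (not isolated)
18 | tert-butyl[2-(1,3-dithian-2-yl)ethoxy]dimethylsilane | CC(C)(C)[Si](C)(C)OCCC1SCCCS1 | intermediate
19 | 2-lithio derivative of 18 | CC(C)(C)[Si](C)(C)OCCC1([Li])SCCCS1 | intermediate (not isolated)
20 | tert-butyldimethyl(2-{2-[3-(2-methyl-1,3-dioxolan-2-yl)prop-2-yn-1-yl]-1,3-dithian-2-yl}ethoxy)silane | CC1(C#CCC2(CCO[Si](C)(C)C(C)(C)C)SCCCS2)OCCO1 | intermediate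
21 | alkenylzirconocene chloride, Zr on C23 cis to H21 (Cp rings drawn σ-bonded in the SMILES) | CC1(/C=C(/[Zr](Cl)(C2C=CC=C2)C2C=CC=C2)CC2(CCO[Si](C)(C)C(C)(C)C)SCCCS2)OCCO1 | intermediate (not isolated)
22 | tert-butyl(2-{2-[(2E)-2-iodo-3-(2-methyl-1,3-dioxolan-2-yl)prop-2-en-1-yl]-1,3-dithian-2-yl}ethoxy)dimethylsilane | CC1(/C=C(/I)CC2(CCO[Si](C)(C)C(C)(C)C)SCCCS2)OCCO1 | intermediate
23 | silyl diene (name in step 13): C11H(SiMe3)=C10(C4 side chain)–C23(CH2–dithiane arm)=C21H–C18(CH3)(dioxolane); 4S, both alkenes E | C=C(C)[C@H](CC(=O)OC)/C(=C\[Si](C)(C)C)/C(CC1(SCCCS1)CCO[Si](C)(C)C(C)(C)C)=C/C2(C)OCCO2 | intermediate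
24 | methyl (E)-4-oxobut-2-enoate | COC(=O)/C=C/C=O | starting material
25 | E,E iminium trifluoroacetate of 24 with (5R)-5-benzyl-2,2,3-trimethylimidazolidin-4-one | COC(=O)/C=C/C=[N+]1\[C@H](Cc2ccccc2)C(=O)N(C)C1(C)C.[O-]C(=O)C(F)(F)F | intermediate (not isolated)
26 | iminium trifluoroacetate of adduct 27 (C16=N+ in place of C16=O) | C=C(C)[C@H](CC(=O)OC)C1=C(CC5(SCCCS5)CCO[Si](C)(C)C(C)(C)C)[C@@H](C2(C)OCCO2)[C@@H](/C=[N+]3\[C@H](Cc4ccccc4)C(=O)N(C)C3(C)C)[C@H](C(=O)OC)[C@H]1[Si](C)(C)C.[O-]C(=O)C(F)(F)F | intermediate (not isolated)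
27 | ring A allylsilane adduct: cyclohexene (C10=C23) with the (S)-C4 side chain on C10, the CH2–dithiane arm on C23, 2-methyl-1,3-dioxolan-2-yl on C21, CHO on C22, CO2Me on C12, SiMe3 on C11; 11R,12R,21S,22R (Si, CHO and ketal mutually cis, CO2Me trans) | C=C(C)[C@H](CC(=O)OC)C1=C(CC5(SCCCS5)CCO[Si](C)(C)C(C)(C)C)[C@@H](C2(C)OCCO2)[C@@H](C=O)[C@H](C(=O)OC)[C@H]1[Si](C)(C)C | intermediate
28 | keto aldehyde: as 27 with acetyl (C18=O, C17H3) on C21 | C=C(C)[C@H](CC(=O)OC)C1=C(CC5(SCCCS5)CCO[Si](C)(C)C(C)(C)C)[C@@H](C(C)=O)[C@@H](C=O)[C@H](C(=O)OC)[C@H]1[Si](C)(C)C | intermediate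
29 | ring C ketol: cyclopentanone C16/C17/C18/C21/C22 cis-fused to ring A, C18 ketone, C16–OH on the convex face (16S) | C=C(C)[C@H](CC(=O)OC)C1=C(CC5(SCCCS5)CCO[Si](C)(C)C(C)(C)C)[C@@H](C(=O)C6)[C@@H]([C@H]6O)[C@H](C(=O)OC)[C@H]1[Si](C)(C)C | intermediate
30 | diol: as 29 with C18 tertiary carbinol (18S, C19 convex, O20 concave), 16S | C=C(C)[C@H](CC(=O)OC)C1=C(CC5(SCCCS5)CCO[Si](C)(C)C(C)(C)C)[C@@H]([C@@](C)(O)C6)[C@@H]([C@H]6O)[C@H](C(=O)OC)[C@H]1[Si](C)(C)C | intermediate
31 | C16 ketone with 18S tertiary carbinol | C=C(C)[C@H](CC(=O)OC)C1=C(CC5(SCCCS5)CCO[Si](C)(C)C(C)(C)C)[C@@H]([C@@](C)(O)C6)[C@@H](C6=O)[C@H](C(=O)OC)[C@H]1[Si](C)(C)C | intermediate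
32 | 16R,18S diol ester (C16–OH concave, cis to C12) | C=C(C)[C@H](CC(=O)OC)C1=C(CC5(SCCCS5)CCO[Si](C)(C)C(C)(C)C)[C@@H]([C@@](C)(O)C6)[C@@H]([C@@H]6O)[C@H](C(=O)OC)[C@H]1[Si](C)(C)C | intermediate (not isolated)
33 | ring B lactone (O15–C13 closed, trans-fused to ring A, cis-fused to ring C), silyl ether at O–C28, SiMe3 on C11 | C=C(C)[C@H](CC(=O)OC)C1=C(CC5(SCCCS5)CCO[Si](C)(C)C(C)(C)C)[C@@H]([C@@](C)(O)C6)[C@@H]([C@@H]6O7)[C@H](C7=O)[C@H]1[Si](C)(C)C | intermediate
34 | primary alcohol: as 33 with free C28–OH | C=C(C)[C@H](CC(=O)OC)C1=C(CC5(SCCCS5)CCO)[C@@H]([C@@](C)(O)C6)[C@@H]([C@@H]6O7)[C@H](C7=O)[C@H]1[Si](C)(C)C | intermediate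
35 | C28 aldehyde: as 34 with C28H=O | C=C(C)[C@H](CC(=O)OC)C1=C(CC5(SCCCS5)CC=O)[C@@H]([C@@](C)(O)C6)[C@@H]([C@@H]6O7)[C@H](C7=O)[C@H]1[Si](C)(C)C | intermediate
36 | spiro alcohol dithiane: the target with C25 as its 1,3-dithiane (23R,28S) | C=C(C)[C@H](CC(=O)OC)C1=C[C@H]2C(=O)O[C@@H]3C[C@](C)(O)[C@@H]([C@@H]32)[C@]12CC4(SCCCS4)C[C@@H]2O | intermediate
37 | CNP0255095.1 (4S,12R,16R,18S,21S,22R,23R,28S) | C=C(C)[C@H](CC(=O)OC)C1=C[C@H]2C(=O)O[C@@H]3C[C@](C)(O)[C@@H]([C@@H]32)[C@]12CC(=O)C[C@@H]2O | target

**Step count and risks**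

Total step count: 23. Longest linear sequence: 17 steps (steps 1–6, 13, 14, 15–23).

Steps most likely to fail:

Step 14 (Diels–Alder). The cycloaddition of the fully substituted, hindered diene may be slower than acid-promoted hydrolysis of its allylic ketal to a dienone that no longer reacts, and regio- or endo-control may erode with a slow reaction. The fallback is an auxiliary-controlled, Lewis acid-promoted Diels–Alder that sets out from 23 and returns at 27. Diene 23 would be combined with (R)-4-benzyl-3-[(E)-4-methoxy-4-oxobut-2-enoyl]oxazolidin-2-one F1 (from monomethyl fumarate via its acid chloride and the lithium salt of (R)-4-benzyloxazolidin-2-one) under Et2AlCl in CH2Cl2 at −78 °C. The chelated imide is then the activated, endo-directing carbonyl, so the same regiochemistry and relative configuration are expected, and the benzyl group of the R auxiliary should expose the dienophile face that leads to 22R. The resulting C16 N-acyloxazolidinone adduct F2 would be cleaved with LiBH4 (THF/MeOH, 0 °C) to the C16 carbinol F3, and Parikh–Doering oxidation would give 27.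

Step 22 (spirocyclisation). The trans-fused lactone holds the C11–Si bond pseudo-equatorial, so overlap with the alkene is poor and protodesilylation or loss of face selectivity at C28 may compete with SE2' attack. The fallback closes ring D before ring B; it sets out from 30 and returns at 36. Diol 30 would be desilylated (HF·pyridine, pyridine, THF) to triol F4, and both carbinols oxidised (SO3·pyridine, DMSO, i-Pr2NEt) to keto aldehyde F5, in which ring A is still free to place the C–Si bond pseudo-axial. BF3·OEt2 at −78 °C would then give spiro hydroxy ketone F6 by attack on the more electrophilic aldehyde. NaBH4 would reduce the C16 ketone from the convex face to the 16R diol ester F7, and warming with pyridinium p-toluenesulfonate in toluene would close the lactone to 36.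

Step 13 (Suzuki coupling). Transmetalation of the α-branched, 1,1-disubstituted alkenylboronate may be slow, so protodeboronation or homocoupling could take over from cross-coupling. The fallback is a Negishi coupling with the roles of the partners exchanged; it sets out from 9 and returns at 23. Boronate 9 would be converted with NaOMe and then I2 (THF, −78 °C, iododeboronation with retention) into methyl (3S,4E)-4-iodo-3-(prop-1-en-2-yl)-5-(trimethylsilyl)pent-4-enoate F8. Alkenylzirconocene 21, prepared from 20 as in step 12 but not iodinated, would be transmetalated with ZnCl2 and coupled with F8 under Pd(PPh3)4 in THF at rt to give 23.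

Further compounds
F1 | step 14 | (R)-4-benzyl-3-[(E)-4-methoxy-4-oxobut-2-enoyl]oxazolidin-2-one | COC(=O)/C=C/C(=O)N1[C@H](Cc2ccccc2)COC1=O
F2 | step 14 | C16 N-acyloxazolidinone analogue of 27 | C=C(C)[C@H](CC(=O)OC)C1=C(CC5(SCCCS5)CCO[Si](C)(C)C(C)(C)C)[C@@H](C2(C)OCCO2)[C@@H](C(=O)N3[C@H](Cc4ccccc4)COC3=O)[C@H](C(=O)OC)[C@H]1[Si](C)(C)C
F3 | step 14 | C16 carbinol analogue of 27 (CH2OH on C22) | C=C(C)[C@H](CC(=O)OC)C1=C(CC5(SCCCS5)CCO[Si](C)(C)C(C)(C)C)[C@@H](C2(C)OCCO2)[C@@H](CO)[C@H](C(=O)OC)[C@H]1[Si](C)(C)C
F4 | step 22 | triol: 30 without the silyl ether | C=C(C)[C@H](CC(=O)OC)C1=C(CC5(SCCCS5)CCO)[C@@H]([C@@](C)(O)C6)[C@@H]([C@H]6O)[C@H](C(=O)OC)[C@H]1[Si](C)(C)C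
F5 | step 22 | keto aldehyde: C16 ketone, C28 aldehyde, 18S carbinol, SiMe3 on C11 | C=C(C)[C@H](CC(=O)OC)C1=C(CC5(SCCCS5)CC=O)[C@@H]([C@@](C)(O)C6)[C@@H](C6=O)[C@H](C(=O)OC)[C@H]1[Si](C)(C)C
F6 | step 22 | spiro hydroxy ketone: ring D closed (23R,28S), C10=C11, C16 ketone, C13 methyl ester | C=C(C)[C@H](CC(=O)OC)C1=C[C@@H](C(=O)OC)[C@@H]3C(=O)C[C@](C)(O)[C@@H]3[C@]12CC4(SCCCS4)C[C@@H]2O
F7 | step 22 | 16R diol ester of the spiro series (open form of 36) | C=C(C)[C@H](CC(=O)OC)C1=C[C@@H](C(=O)OC)[C@@H]3[C@H](O)C[C@](C)(O)[C@@H]3[C@]12CC4(SCCCS4)C[C@@H]2O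
F8 | step 13 | methyl (3S,4E)-4-iodo-3-(prop-1-en-2-yl)-5-(trimethylsilyl)pent-4-enoate | C=C(C)[C@H](CC(=O)OC)/C(I)=C\[Si](C)(C)C
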